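The charge of Z is small: 21 mM against 105 mM of X, so Z is the limiting reagent. If each reacted Z takes at most one X, at most 20.0% of the X can go, so at least 80.0% of it stays in this flask, the eta run carried on to 30 h.

the same everywhere: Z 21 mM (fed, over 3.0 h)

| charge | X | remark | time |
|---|---|---|---|
| eta | 105 mM | the very flask that is asked about, followed so far |  |
| theta | 70 mM | run made earlier |  |
| flask | 105 mM |  | 30 h |

| run | time / h | Z / % | L / % |
|---|---|---|---|
| eta | 0.500 | 8.1 | 2.3 |
| eta | 0.833 | 14.9 | 3.2 |
| eta | 1.33 | 21.5 | 2.3 |
| eta | 2.00 | 32.8 | 5.5 |
| eta | 4.00 | 42.5 | 16.9 |
| eta | 6.00 | 41.1 | 25.0 |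
| theta | 1.50 | 30.2 | 3.7 |
| theta | 3.00 | 57.7 | 8.3 |
| theta | 5.00 | 51.3 | 17.8 |
| theta | 8.00 | 47.9 | 23.8 |
| theta | 12.0 | 47.2 | 23.1 |
| theta | 20.0 | 45.8 | 23.2 |

(standard deviation of a reading: 1 percentage point)

1. which holds at 30 h: what has brought the reaction to rest, or that it has not come to rest (it is still moving / X has run out first / forward and back rates have come level / all of Z has reacted)
2. conversion of Z at 30 h
3. amount of L at 30 h, in percent of the Z charged
4. amount of E at 30 h, in percent of the Z charged

- the numbers in the tables scatter with a standard deviation of 1 percentage point
- a reading or a percentage of L counts all its forms, free or not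
- the reaction counts as stopped when no species that holds the Z changes by six tenths of a point or more over the second half of the time
- percentages count the whole charge, also what has not yet gone in
- what has gone from Z into another species counts as reacted, even if it can come back
- a reading of Z is of its free form alone

Has theta, the run with less X, come to rest, and on what? From 8.00 h to 20.0 h its Z goes from 47.9% to 45.8% and its L from 23.8% to 23.2%, with a scatter of 1 percentage point in each reading. The mean reading of free Z there is 47.0%, so, at no more than one X per reacted Z, at least 58.9 mM of X stands free in theta, more than the whole charge of Z. You therefore read theta's rest as a balance of forward and back rates.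

Will the flask get there in time? After its feed it has 5.40 times the span theta needed after its own feed, so I expect rest.

How far does it go? Take the hold, the reacted Z per free Z, divided by the free X: theta gives 0.0192 mM⁻¹. Holding the charge of Z as in theta, and with 84.0 mM of X as a first guess, conversion comes to 61.7%. At one X per reacted Z that leaves 92.0 mM of X, and my reckoning ends at 63.8%.

The forecast says forward and back rates have come level, with conversion 61.5% (58% to 66%), L 28% (24% to 35%) and E 33.5% (28% to 38%), since "L has levelled by equilibrium".

The flask gives forward and back rates have come level, with conversion 63.3%, L 27.4% and E 29.3%.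

    Z + X ⇌ E (K = 8.60 M⁻¹, k = 180 M⁻¹ h⁻¹)
    E ⇌ L (K = 0.710, k = 0.260 h⁻¹)
    Z + L ⇌ D, settled at all times (K = 41.0 M⁻¹)

D, at 13.2% of the charge in the flask at 30.0 h, counts as reacted Z and so stands inside the hold. The flask's own hold, from its conversion and the 89% of X left, is 0.0185 mM⁻¹ against 0.0192 mM⁻¹. Now take the same flask with 420 mM of X, where 96% of that X is left at 30.0 h, which is 403 mM. The hold then gives a conversion of 88.6%, and that flask gives 86.6%.

The readings stem from a simulated flask for substances that don't exist, noise included.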